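The run of 15 s is shorter than the electrophile's half-life towards product but longer than the free leaving group's half-life, so you reckon this flask by mean rates, not by its starting rate.

electrophile 0.050 M; nucleophile 0.150 M; buffer base 0.150 M; buffer acid 5.00 mM; time 15 s

    protonated nucleophile ⇌ nucleophile + acid, settled at all times (K1 = 1.0 × 10⁻⁷ M)
    leaving group → by-product carried off (k2 = 0.0637 s⁻¹)
    electrophile + leaving group ⇌ idle adduct, settled at all times (K3 = 85 M⁻¹)
    buffer acid ⇌ buffer base + acid, settled at all times (K4 = 6.3 × 10⁻⁷ M)
    electrophile + nucleophile → acid + product + leaving group (k5 = 0.185 M⁻¹ s⁻¹)

1. part of the electrophile that has reacted at 15 s
2. pH of the solution at 15 s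

- acid is the free proton; pH is minus the decimal logarithm of its molar concentration
- amounts and yields of leaving group count idle adduct too
- what has gone from electrophile into another species counts as reacted, even if it can come back
- run time (flask): 15 s

Set the three known measures side by side:

- electrophile towards product, by that step alone at the charges: half-life 25 s
- free leaving group towards by-product, by that step alone: half-life 11 s
- idle adduct per free leaving group at the start: 4.2

Read the first row as a pseudo-first-order count. The drive, the share of the charged electrophile that would become product if the starting rate held for the run, is 0.416. Both reactants fall, so you multiply the drive by their mean free shares.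

For the nucleophile, put every proton on it, those of the buffer acid and those of a mean turnover: its mean share is 0.897.

Read the third row at an electrophile share of 0.5: adduct per free leaving group is 2.12, so the bound share is 0.680.

The second row then takes a little away: 0.847 of the released leaving group stays.

Take the electrophile's mean share as one minus half of what has reacted. My reckoning gives a product share of 0.289 and, with the adduct added, c of 45.5 %. It goes no further, so I give no pH by hand.

The forecast says 45.5 % (42 % to 49 %) and pH 7.91 (7.85 to 7.97), on the ground that “most of the leaving group released sits in the idle adduct”.

This flask gives c of 44.0 % at pH 7.89: product 27.3 %, idle adduct 16.7 %, free electrophile 56 %. At 6.07 s the free leaving group's half-life by its carrying off is 11 s, shorter than the electrophile's 28 s towards product. In this flask product is 0.656 of the drive. The neighbour flask charged with 0.38 M of nucleophile has a drive of 1.05 and reaches product 50.1 %, which is 0.477 of its drive, with free electrophile at 28 %.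

(The numbers belong to no real substance; the result is computed.)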